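Early in the dawn run, at 4.00 h, monomer in chains reads 6.0% of the free monomer charged, and at 12.0 h it reads 19.6%, so within the scatter the line is straight. Initiator starts living ends on free monomer, but it also reacts with impurity and with itself. A living end, however, comes out of each addition unchanged, like a catalyst. A straight line therefore says that the ends stand at a steady number from early on, with free monomer falling pseudo-first-order. Each end then has a turnover, the units it adds per hour, and if ends begin early and keep working, the average length is turnover times time, however many ends share the free monomer.

all flasks: free monomer 0.050 M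
- summer: initiator 7 mM; impurity 6 mM; run made earlier
- dawn: initiator 11 mM; impurity 6 mM; run made earlier
- midnight: initiator 5 mM; impurity 12 mM; run made earlier
- flask: initiator 5.0 mM; impurity 6.0 mM; time 20 h

| run | time / h | monomer in chains / % | free monomer / % |
|---|---|---|---|
| summer | 0.833 | 0.5 | 98.7 |
| summer | 2.50 | 4.0 | 96.5 |
| summer | 4.00 | 4.1 | 95.0 |
| summer | 6.00 | 7.9 | 93.7 |
| summer | 10.0 | 10.1 | 88.8 |
| summer | 12.0 | 12.8 | 87.3 |
| dawn | 2.00 | 2.8 | 96.0 |
| dawn | 4.00 | 6.0 | 92.7 |
| dawn | 6.00 | 9.4 | 89.4 |
| dawn | 8.00 | 11.9 | 87.6 |
| dawn | 10.0 | 17.1 | 83.8 |
| dawn | 12.0 | 19.6 | 81.6 |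
| midnight | 1.00 | 0.4 | 98.0 |
| midnight | 3.00 | 0.7 | 99.9 |
| midnight | 6.00 | 2.6 | 96.1 |
| midnight | 8.00 | 2.1 | 95.3 |
| midnight | 12.0 | 6.0 | 94.9 |

(scatter of a reading: 1 percentage point)

1. whether the average number of monomer units in a chain (chains begun, living or dead) reaches 400 by 20 h (yes / no)
2. average number of monomer units in a chain (chains begun, living or dead) at 20 h

- the average divides the monomer in chains by the number of chains begun, living and dead together
- reactions considered so far: initiator + impurity -> spent initiator A; 2 initiator -> spent initiator B; free monomer + living end -> monomer in chains + living end; free monomer + initiator -> living end + monomer in chains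
- the earlier runs do not show the number of chains; that part of a forecast is a guess

So ask what turnover the flask needs: the wanted length over the time allowed, 20.0 h⁻¹.

The neighbour is the midnight run, with the flask's initiator but 12 mM of impurity; its slope reads 0.250 mM h⁻¹. The summer run reads 0.533 mM h⁻¹ at 7 mM of initiator, and scaled to the flask's 5.0 mM that gives 0.381 mM h⁻¹, faster than midnight. By my reckoning the flask holds 1.52 times midnight's ends, yet with free monomer nearly alike each end works at nearly the same pace, so I expect nearly the same length in both. The runs show slopes, not ends, but the flask meets its need if its ends stay under 0.0190 mM, which is 0.380% of its initiator. With 12 mM of impurity the midnight slope stands below that scaled figure, which a start outrunning the impurity wouldn't show, so I lean to yes, as a guess.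

The forecast answers no with a length of 8, and of the chains a length of 400 asks for it says “which is unlikely”, where I lean the other way.

The simulation answers yes, with a length of 710 at 20 h.

    initiator + impurity → spent initiator A (k = 3500 M⁻¹ h⁻¹)
    2 initiator → spent initiator B (k = 2600 M⁻¹ h⁻¹)
    free monomer + living end → monomer in chains + living end, rate k3*[living end]*[free monomer] (k = 780 M⁻¹ h⁻¹)
    free monomer + initiator → living end + monomer in chains (k = 1.20 M⁻¹ h⁻¹)

The flask holds 1.19 × 10⁻⁵ M of living end at 20.0 h, under my ceiling. Its turnover over the whole run comes to 35.5 h⁻¹, above the 20.0 h⁻¹ it needed. With twice the impurity, which is midnight's charge, the length at the end is 742, a turnover of 37.1 h⁻¹.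

All runs were generated by integration on assumed constants.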